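## Structural features

The target is an achiral, fully aromatic tetramer (C24H18O14): four benzene rings joined only by three diaryl ether oxygens, all of which sit on ring B. Ring B is penta-oxygenated (B1–O–ring A, B3–OH, B4–O–ring C, B5–OH, B6–O–ring D, with B2 the only C–H). Ring A is a 2,4,6-trihydroxyphenyl group and rings C and D are identical 3,4,5-trihydroxyphenyl groups. There are no stereocentres, so nothing has to be set or guarded against epimerisation. The fragile elements are the eleven free phenols: the pyrogallol rings C and D autoxidise readily, and the 1,3,5-oxygenated rings are open to C-protonation and ether exchange in strong acid, so the free polyphenol should appear only in the last operation. The real difficulty is ring B: five contiguous oxygens must each carry the right one of four different substituents, and each of the three ether oxygens is flanked by two ortho substituents, which makes the polarity of every ether coupling decisive. The key step exploits the fact that C4–O and D4–O are the only oxygens of rings C and D outside a 1,3,5-pattern and that each lies ortho to a ring hydroxyl (C3–OH, D3–OH). Without them, rings B, C and D all come from one 1,3,5-trisubstituted building block, and the C3/D3 hydroxyls can carry the oxidant to C4/D4.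

## Logic of the disconnections

13 to 12. The seven O–CH3 bonds (rings A and B, C5, D5) are cut last. Methyl is the one cap that survives copper and palladium catalysis, hydrogenolysis and the oxidant, so a single permanent group serves the whole route and no free polyphenol is handled before the end. The forward step must cleave seven aryl methyl ethers completely, leave three diaryl ethers intact and exclude air.

12 to 10 (key disconnection). The C4–O and D4–O bonds are cut, the species actually formed being 11. These two oxygens are the only ones that make rings C and D different from ring B, and each has a neighbouring hydroxyl that can hold a pentavalent iodine oxidant. The gain is that rings C and D become plain 1,3,5-oxygenated rings made from the same 2 as ring B, and the oxidation-prone vicinal oxygens are absent from eight of the ten steps. The demand is delivery of oxygen to the carbon between hydroxyl and methoxy on both rings. The C5/D5 oxygens are kept as methyl ethers: in a 1,3,5-oxygenated ring every free carbon is ortho or para to all three oxygens, so no spectator group shifts the electronic balance between C4 and C2 much, and the smallest cap gives the largest steric contrast with the ring B side.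

10 to 9. The two O–CH2Ph bonds at C3 and D3 are cut. The hydroxyls that bind the oxidant must be the only free ones in 10 and must be masked during ether formation; benzyl is orthogonal to methyl and leaves under neutral conditions. The forward step only has to be a clean hydrogenolysis, and 9 contains no other reducible group.

9 to 8 and two molecules of 2. The aryl C–O bonds between the B4/B6 oxygens and C1/D1 are cut so that both oxygens stay on ring B. This puts the steric burden on the nucleophile (each hydroxyl of 8 is flanked by two ortho groups) and leaves an unhindered bromide as electrophile, the polarity in which copper-mediated ether formation tolerates crowding. Both arms come from a compound already in hand. The demand is a twofold arylation, the second at a hydroxyl between a methoxy group and the ring A ether, with oxygen excluded.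

8 to 7. The B4–O and B6–O bonds are traced back to C–Br bonds, because bromine, unlike hydroxyl, can be placed on ring B site-selectively. The forward step must hydroxylate two aryl bromides that are each flanked by two oxygens.

7 to 6 to 5. The B5 O–CH3 bond and then the B4–Br and B6–Br bonds are cut. With B5 as a free hydroxyl, B4 and B6 are exactly its two ortho carbons, and ring B is the only phenol ring and so more reactive than ring A. The penta-substituted ring B is thereby reduced to a 1,3,5-pattern. The demand is ortho,ortho' over para bromination and ring B over ring A.

5 to 4 to 2 and 3. The benzyl O–C bond at B5 and then the B1–O aryl bond are cut, the oxygen staying on ring A. The hindered 3 is the nucleophile and 2 the unhindered electrophile; both partners are simple. The forward coupling must cope with an easily oxidised phenol.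

2 to 1. The benzyl O–C bond is cut. 1 already carries the three different groups (Br, OH, OMe) that ring B needs and that rings C and D need.

## Other disconnections considered

Alternative 1: The cut lies inside ring B, at the B2–B3 bond: ring B is unravelled to a four-membered ring holding B3–B6 and a 1-(aryloxy)vinyl unit holding B1 and B2. In the forward step, heating cyclobutenone A1 (racemic at its quaternary carbon, which is lost on aromatisation) would open the four-membered ring by 4π-electrocyclic reaction to a dienylketene. 6π-Electrocyclisation onto the vinyl terminus and tautomerisation would give phenol A2.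
- In favour: all five oxygens of ring B arrive in fixed positions and in distinguishable forms (free OH at B3, silyl ether at B6, methoxy at B5, ring C on B4, ring A on B1). On regiocontrol of ring B this is better than the chosen plan, which depends on a site-selective bromination (step 4). Two crowded aryl–oxygen bonds are made on non-aromatic carbons. Rings C and D enter with their 3,4,5-oxygens in place, so the site-selectivity risk of step 9 does not exist; on that point it is also the better. The pericyclic cascade needs no reagent and is mechanistically as well founded as the oxidation of step 9 (equal).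
- Against: A1 requires addition of an α-metalated aryl vinyl ether bearing the hindered ring A to an unsymmetrical aryloxy squarate, with control of which carbonyl is attacked, and such a squarate can also exchange its aryloxy group. Ring D must still be joined to the B6 oxygen after desilylation, at the most crowded site of the molecule, and B3 capped first. The final deprotection would have to cleave eleven methyl ethers, against seven here.
- Step economy: about equal in number, but with more steps on specialised intermediates.

Alternative 2: The B3–O and B5–O bonds are cut in the sense that these oxygens replace formyl carbons; before that, the B4–O and B6–O ether bonds are made by nucleophilic aromatic substitution. In the forward step, peracid would convert dialdehyde A3 by two Baeyer–Villiger (Dakin-type) aryl migrations into a bis(formate), whose cleavage gives resorcinol A4.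
- In favour: the formyl groups ortho and para to B4 and B6 turn the two most congested ether formations into addition–elimination reactions that need no metal. For these bonds it is better than the copper coupling of step 7. Migration of an electron-rich aryl group in the Criegee intermediate is strongly favoured, so the key step is at least as dependable as step 9 and has no regiochemical question (better).
- Against: in A3 and A4 the B1 oxygen is a benzyl ether, so ring A would have to be attached later to the B1 hydroxyl. That calls for a 2,4,6-trioxygenated aryl electrophile, di-ortho-substituted and electron-rich, the least favourable polarity for aryl ether synthesis; the chosen plan makes this bond in step 2 with ring A as nucleophile. The new B3 and B5 hydroxyls must be capped before that coupling, peracid may also attack the electron-rich trimethoxyphenoxy rings, and the penta-substituted dihalo dialdehyde needed for the substitution is a multistep target itself.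
- Step economy: probably two or three steps longer.

Alternative 3: The A1–A2 bond is cut, so that ring A is built last from an open chain hanging on the B1 oxygen. In the forward step, base would convert the aryloxymethyl ketone carbon of keto enoate A5 into an enolate that attacks the ester carbonyl (intramolecular Claisen condensation). The six-membered dione would aromatise to resorcinol A6.
- In favour: the A1–O bond, flanked on ring A by two oxygens, is made as a simple alkylation of a phenol with an α-halo ketone, not as an aryl coupling. The closure mirrors the polyketide origin of such rings, so it is as biomimetic as the chosen plan (equal). The free A2/A6 hydroxyls of A6 are no drawback because the last step unmasks everything (equal).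
- Against: it leaves the real problem untouched, since a ring B–C–D phenol with all of ring B's oxygens differentiated must first be made by other means. In A5 the methylene between enol ether and ketone is more acidic than the aryloxymethyl carbon. O-Acylation of the ketone enolate to a pyranone competes with C-acylation. The ring-forming step would fall on the most advanced intermediate. The chosen plan already makes the A–B ether in step 2 from two simple partners in the favourable polarity, so this disconnection solves a problem that the plan does not have.
- Step economy: clearly longer.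

Key step: step 9

Assumption: 1 and 3 are taken as purchased, and from step 6 onward all operations are run under argon in degassed solvents because the intermediates are electron-rich phenols.

## Route

Step 1
Reactants: 1 3-bromo-5-methoxyphenol
Product: 2 1-(benzyloxy)-3-bromo-5-methoxybenzene
Conditions: BnBr, K2CO3, DMF, rt
Reagents that add atoms: benzyl bromide, BrCc1ccccc1
Why: Williamson ether synthesis: the phenoxide of 1 displaces bromide from benzyl bromide, the aryl bromide is inert, and the benzyl group marks the oxygen that is freed again later (B5 in step 3; C3 and D3 in step 8).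

Step 2
Reactants: 2 1-(benzyloxy)-3-bromo-5-methoxybenzene; 3 2,4,6-trimethoxyphenol
Product: 4 2-[3-(benzyloxy)-5-methoxyphenoxy]-1,3,5-trimethoxybenzene
Conditions: CuI (10 mol%), picolinic acid (20 mol%), K3PO4, DMSO, 90 °C, Ar
Reagents that add atoms: none
Why: Ullmann-type copper-catalysed O-arylation: the crowded partner (two ortho methoxy groups) is the phenoxide and the bromide is unhindered, the polarity in which this coupling tolerates congestion; picolinic acid keeps monovalent copper active and air is excluded because 3 is easily oxidised.

Step 3
Reactants: 4 2-[3-(benzyloxy)-5-methoxyphenoxy]-1,3,5-trimethoxybenzene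
Product: 5 3-methoxy-5-(2,4,6-trimethoxyphenoxy)phenol
Conditions: H2 (1 atm), Pd/C, EtOAc/MeOH, rt
Reagents that add atoms: none
Why: Catalytic hydrogenolysis of the benzyl ether; the diaryl ether and the methyl ethers are inert, and the freed B5 hydroxyl is the handle for step 4.

Step 4
Reactants: 5 3-methoxy-5-(2,4,6-trimethoxyphenoxy)phenol
Product: 6 2,6-dibromo-3-methoxy-5-(2,4,6-trimethoxyphenoxy)phenol
Conditions: NBS (2.05 equiv), i-Pr2NH (20 mol%), CH2Cl2, −20 to 0 °C
Reagents that add atoms: N-bromosuccinimide, O=C1CCC(=O)N1Br
Why: Electrophilic aromatic bromination directed by the free hydroxyl (amine-mediated ortho-bromination of phenols): ring B is the only phenol ring and should react far faster than ring A, and the secondary amine turns NBS into an N-bromoamine that hydrogen-bonds to the phenol and hands bromine to its two ortho carbons (B4, B6) in preference to the para carbon B2.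

Step 5
Reactants: 6 2,6-dibromo-3-methoxy-5-(2,4,6-trimethoxyphenoxy)phenol
Product: 7 2,4-dibromo-1,3-dimethoxy-5-(2,4,6-trimethoxyphenoxy)benzene
Conditions: MeI, K2CO3, DMF, rt
Reagents that add atoms: iodomethane, CI
Why: Williamson methylation of the acidic 2,6-dibromophenol; it fixes B5 as a methyl ether so that rings A and B carry no hydroxyl in the key step.

Step 6
Reactants: 7 2,4-dibromo-1,3-dimethoxy-5-(2,4,6-trimethoxyphenoxy)benzene
Product: 8 2,4-dimethoxy-6-(2,4,6-trimethoxyphenoxy)benzene-1,3-diol
Conditions: Pd2(dba)3 (4 mol%), t-BuXPhos (16 mol%), KOH, 1,4-dioxane/H2O, 100 °C, Ar; then aq. HCl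
Reagents that add atoms: potassium hydroxide, [K+].[OH-]
Why: Palladium-catalysed hydroxylation of aryl bromides: zerovalent palladium carrying the bulky biaryl phosphine inserts into each C–Br bond, hydroxide replaces bromide on the metal and C–O reductive elimination releases the phenoxide; the bulky ligand is what makes di-ortho-substituted bromides viable, and the hindered phenoxide should not compete as a nucleophile in the aqueous medium.

Step 7
Reactants: 8 2,4-dimethoxy-6-(2,4,6-trimethoxyphenoxy)benzene-1,3-diol; 2 1-(benzyloxy)-3-bromo-5-methoxybenzene (two molecules incorporated)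
Product: 9 2-{2,4-bis[3-(benzyloxy)-5-methoxyphenoxy]-3,5-dimethoxyphenoxy}-1,3,5-trimethoxybenzene
Conditions: 2 (2.6 equiv), CuI (20 mol%), picolinic acid (40 mol%), K3PO4, DMSO, 100 °C, Ar
Reagents that add atoms: none
Why: Twofold Ullmann-type O-arylation under the conditions of step 2: the B4 hydroxyl is a 2,6-dimethoxyphenol like 3, the B6 hydroxyl (between a methoxy group and the ring A ether) is slower and is driven by excess 2; both steric burdens again lie on the nucleophile.

Step 8
Reactants: 9 2-{2,4-bis[3-(benzyloxy)-5-methoxyphenoxy]-3,5-dimethoxyphenoxy}-1,3,5-trimethoxybenzene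
Product: 10 3,3'-{[2,4-dimethoxy-6-(2,4,6-trimethoxyphenoxy)-1,3-phenylene]bis(oxy)}bis(5-methoxyphenol) (ring A–B–C–D tetramer with rings C and D as 3-hydroxy-5-methoxyphenyl ethers)
Conditions: H2 (1 atm), Pd/C, EtOAc/MeOH, rt
Reagents that add atoms: none
Why: Catalytic hydrogenolysis of the two benzyl ethers frees exactly the C3 and D3 hydroxyls; all other oxygens stay capped, so 10 has just the two phenols that the oxidant can bind.

Step 9
Reactants: 10 3,3'-{[2,4-dimethoxy-6-(2,4,6-trimethoxyphenoxy)-1,3-phenylene]bis(oxy)}bis(5-methoxyphenol)
Product: 12 5,5'-{[2,4-dimethoxy-6-(2,4,6-trimethoxyphenoxy)-1,3-phenylene]bis(oxy)}bis(3-methoxybenzene-1,2-diol), via bis(ortho-quinone) 11 (not isolated)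
Conditions: 2-iodoxybenzoic acid (2.4 equiv), DMF, rt, dark; then aq. Na2S2O4
Reagents that add atoms: 2-iodoxybenzoic acid, O=C1OI(O)(=O)c2ccccc12
Why: Each free hydroxyl (C3–OH, D3–OH) should exchange onto the pentavalent iodine of the reagent; an oxo ligand is then passed within this complex to the neighbouring ring carbon while the iodine falls to the trivalent state, and tautomerisation with a second reductive collapse releases the ortho-quinone and 2-iodobenzoic acid, so that one equivalent of oxidant per ring forms the C4–O and D4–O bonds. Dithionite added to the same flask reduces the bis(ortho-quinone) 11 to the bis-catechol 12 before the electrophilic quinones can add nucleophiles. The closest known reaction type is the regioselective oxidation of electron-rich phenols to ortho-quinones by 2-iodoxybenzoic acid with reductive work-up, in effect an ortho-hydroxylation. No ring is closed and no stereocentre is created. Three selectivities are needed: ortho over para, secured by the tethered delivery from the oxygen-bound iodine, which cannot reach C6 or D6; rings C and D over rings A and B, secured because A and B have no hydroxyl to bind the reagent; and C4/D4 over C2/D2, which is the delicate one. For the last, the two candidate carbons are electronically almost alike (each is ortho to one ether oxygen and para to the other), so the substrate offers a steric bias only: at C2/D2 the oxygen must enter next to the ether oxygen that carries ring B with its two ortho substituents, at C4/D4 next to a methoxy group whose methyl can turn away. Dilute solution at room temperature and prompt reduction are chosen to let this bias operate and to keep the half-oxidised intermediate from reacting with itself.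

Step 10
Reactants: 12 5,5'-{[2,4-dimethoxy-6-(2,4,6-trimethoxyphenoxy)-1,3-phenylene]bis(oxy)}bis(3-methoxybenzene-1,2-diol)
Product: 13 5,5'-{[2,4-dihydroxy-6-(2,4,6-trihydroxyphenoxy)-1,3-phenylene]bis(oxy)}bis(benzene-1,2,3-triol) (target)
Conditions: BBr3 (20 equiv), CH2Cl2, −78 °C to rt, Ar; then H2O, 0 °C
Reagents that add atoms: none
Why: Lewis acid cleavage of aryl methyl ethers: boron binds each ether oxygen and bromide removes the methyl group by SN2 displacement as bromomethane, while the diaryl ether oxygens offer no sp3 carbon and should stay intact; hydrolysis of the aryloxyboranes under argon gives the polyphenol.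

## Compound list

1 | 3-bromo-5-methoxyphenol | COc1cc(O)cc(Br)c1 | starting material
2 | 1-(benzyloxy)-3-bromo-5-methoxybenzene | COc1cc(Br)cc(OCc2ccccc2)c1 | intermediate
3 | 2,4,6-trimethoxyphenol | COc1cc(OC)c(O)c(OC)c1 | starting material
4 | 2-[3-(benzyloxy)-5-methoxyphenoxy]-1,3,5-trimethoxybenzene | COc1cc(OC)c(Oc2cc(OC)cc(OCc3ccccc3)c2)c(OC)c1 | intermediate
5 | 3-methoxy-5-(2,4,6-trimethoxyphenoxy)phenol | COc1cc(O)cc(Oc2c(OC)cc(OC)cc2OC)c1 | intermediate
6 | 2,6-dibromo-3-methoxy-5-(2,4,6-trimethoxyphenoxy)phenol | Oc1c(Br)c(OC)cc(Oc2c(OC)cc(OC)cc2OC)c1Br | intermediate
7 | 2,4-dibromo-1,3-dimethoxy-5-(2,4,6-trimethoxyphenoxy)benzene | COc1c(Br)c(OC)cc(Oc2c(OC)cc(OC)cc2OC)c1Br | intermediate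
8 | 2,4-dimethoxy-6-(2,4,6-trimethoxyphenoxy)benzene-1,3-diol | COc1c(O)c(OC)cc(Oc2c(OC)cc(OC)cc2OC)c1O | intermediate
9 | 2-{2,4-bis[3-(benzyloxy)-5-methoxyphenoxy]-3,5-dimethoxyphenoxy}-1,3,5-trimethoxybenzene | COc1cc(OC)c(Oc2cc(OC)c(Oc3cc(OC)cc(OCc4ccccc4)c3)c(OC)c2Oc2cc(OC)cc(OCc3ccccc3)c2)c(OC)c1 | intermediate
10 | 3,3'-{[2,4-dimethoxy-6-(2,4,6-trimethoxyphenoxy)-1,3-phenylene]bis(oxy)}bis(5-methoxyphenol) | COc1cc(OC)c(Oc2cc(OC)c(Oc3cc(O)cc(OC)c3)c(OC)c2Oc2cc(O)cc(OC)c2)c(OC)c1 | intermediate
11 | 5,5'-{[2,4-dimethoxy-6-(2,4,6-trimethoxyphenoxy)-1,3-phenylene]bis(oxy)}bis(3-methoxycyclohexa-3,5-diene-1,2-dione) | COc1cc(OC)c(Oc2cc(OC)c(OC3=CC(=O)C(=O)C(OC)=C3)c(OC)c2OC2=CC(=O)C(=O)C(OC)=C2)c(OC)c1 | intermediate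
12 | 5,5'-{[2,4-dimethoxy-6-(2,4,6-trimethoxyphenoxy)-1,3-phenylene]bis(oxy)}bis(3-methoxybenzene-1,2-diol) | COc1cc(OC)c(Oc2cc(OC)c(Oc3cc(O)c(O)c(OC)c3)c(OC)c2Oc2cc(O)c(O)c(OC)c2)c(OC)c1 | intermediate
13 | 5,5'-{[2,4-dihydroxy-6-(2,4,6-trihydroxyphenoxy)-1,3-phenylene]bis(oxy)}bis(benzene-1,2,3-triol) | Oc1cc(O)c(Oc2cc(O)c(Oc3cc(O)c(O)c(O)c3)c(O)c2Oc2cc(O)c(O)c(O)c2)c(O)c1 | target

## Step count and least certain steps

Total step count: 10. Longest linear sequence: 10 steps (1 to 13; 2 is made once and used in steps 2 and 7).

Step 9 (key step). The most likely failure is insufficient site selectivity: delivery of oxygen to C2 or D2 in competition with C4 and D4, because both ortho carbons of each phenol lie between two oxygens and differ only in the size of the neighbouring group. A second failure is self-condensation of the half-oxidised intermediate through its electrophilic quinone. The fallback gives up late oxygenation and brings the C4 and D4 oxygens in with the rings. It sets out from 8, which would be coupled under the conditions of step 7 with purchased 5-bromo-1,2,3-trimethoxybenzene F1 to give 2-[3,5-dimethoxy-2,4-bis(3,4,5-trimethoxyphenoxy)phenoxy]-1,3,5-trimethoxybenzene F2. Exhaustive demethylation of F2 with BBr3 as in step 10 comes back to the route at 13.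

Step 7. The second arylation, at the B6 hydroxyl between a methoxy group and the ring A ether, may stall, and the electron-rich resorcinol may degrade oxidatively under hot basic copper conditions. The fallback reverses the polarity and avoids the free diol. It sets out from 7. Purchased 5-methoxyresorcinol F3 would be monobenzylated (BnBr, K2CO3, DMF; the statistical mixture is separable) to 3-(benzyloxy)-5-methoxyphenol F4. 7 would then be coupled twice with F4 by palladium-catalysed C–O coupling (Pd(OAc)2, t-BuXPhos, K3PO4, toluene, 100 °C), coming back at 9 and bypassing step 6.

Step 6. Oxidative addition at two C–Br bonds that are each flanked by two oxygens may be slow, so that hydrodebromination or incomplete conversion to the monophenol takes over. The fallback replaces catalysis by organolithium chemistry. It sets out from 7: double bromine–lithium exchange (t-BuLi, THF, −78 °C), trapping with B(OMe)3 and hydrolysis would give [2,4-dimethoxy-6-(2,4,6-trimethoxyphenoxy)-1,3-phenylene]diboronic acid F5. Oxidation with H2O2/NaOH comes back at 8.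

Step 4. Bromination may lose site selectivity: attack at B2 (para to the hydroxyl), over-bromination, or attack on the electron-rich ring A. The fallback fixes the positions of the B4 and B6 oxygens through the starting material. It sets out from 3 and comes back at 8, replacing steps 2 to 6; 2 is still made by step 1 for step 7. The sequence would be:
- Purchased 2-methoxybenzene-1,3-diol F6 is dibenzylated (BnBr, K2CO3, DMF) to 1,3-bis(benzyloxy)-2-methoxybenzene F7.
- NBS (2 equiv, MeCN) brominates the two carbons para to the benzyloxy groups to give 1,5-dibromo-2,4-bis(benzyloxy)-3-methoxybenzene F8.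
- One bromide of the symmetric F8 is coupled with 3 (1 equiv) under the conditions of step 2 to give 1-bromo-2,4-bis(benzyloxy)-3-methoxy-5-(2,4,6-trimethoxyphenoxy)benzene F9. This is regiochemically unambiguous, at the price of a statistical mixture.
- Copper-catalysed methoxylation (CuI, NaOMe, MeOH/DMF, 110 °C) gives 1,3-bis(benzyloxy)-2,4-dimethoxy-6-(2,4,6-trimethoxyphenoxy)benzene F10.
- Hydrogenolysis (H2, Pd/C) gives 8.

Step 10. Cleavage of all seven methyl ethers may remain incomplete, the aqueous acid of the quench may promote ether exchange at the 1,3,5-oxygenated rings, and the pyrogallol rings may autoxidise during isolation. The fallback changes the isolation strategy and sets out from 12. After the BBr3 treatment the volatiles would be removed and the crude polyphenol acetylated directly (Ac2O, pyridine, DMAP) to 5,5'-{[2,4-diacetoxy-6-(2,4,6-triacetoxyphenoxy)-1,3-phenylene]bis(oxy)}bis(benzene-1,2,3-triyl) hexaacetate F11, the undecaacetate of 13. F11 is stable to air and can be purified by chromatography, which also removes partly methylated material. Deacetylation under argon (catalytic NaOMe, degassed MeOH, 0 °C, then acidic resin) comes back at 13.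

## Further compounds

F1 | step 9 | 5-bromo-1,2,3-trimethoxybenzene (purchased) | COc1cc(Br)cc(OC)c1OC
F2 | step 9 | 2-[3,5-dimethoxy-2,4-bis(3,4,5-trimethoxyphenoxy)phenoxy]-1,3,5-trimethoxybenzene | COc1cc(OC)c(Oc2cc(OC)c(Oc3cc(OC)c(OC)c(OC)c3)c(OC)c2Oc2cc(OC)c(OC)c(OC)c2)c(OC)c1
F3 | step 7 | 5-methoxyresorcinol (purchased) | COc1cc(O)cc(O)c1
F4 | step 7 | 3-(benzyloxy)-5-methoxyphenol | COc1cc(O)cc(OCc2ccccc2)c1
F5 | step 6 | [2,4-dimethoxy-6-(2,4,6-trimethoxyphenoxy)-1,3-phenylene]diboronic acid | COc1cc(Oc2c(OC)cc(OC)cc2OC)c(B(O)O)c(OC)c1B(O)O
F6 | step 4 | 2-methoxybenzene-1,3-diol (purchased) | COc1c(O)cccc1O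
F7 | step 4 | 1,3-bis(benzyloxy)-2-methoxybenzene | COc1c(OCc2ccccc2)cccc1OCc1ccccc1
F8 | step 4 | 1,5-dibromo-2,4-bis(benzyloxy)-3-methoxybenzene | COc1c(OCc2ccccc2)c(Br)cc(Br)c1OCc1ccccc1
F9 | step 4 | 1-bromo-2,4-bis(benzyloxy)-3-methoxy-5-(2,4,6-trimethoxyphenoxy)benzene | COc1c(OCc2ccccc2)c(Br)cc(Oc2c(OC)cc(OC)cc2OC)c1OCc1ccccc1
F10 | step 4 | 1,3-bis(benzyloxy)-2,4-dimethoxy-6-(2,4,6-trimethoxyphenoxy)benzene | COc1cc(Oc2c(OC)cc(OC)cc2OC)c(OCc2ccccc2)c(OC)c1OCc1ccccc1
F11 | step 10 | 5,5'-{[2,4-diacetoxy-6-(2,4,6-triacetoxyphenoxy)-1,3-phenylene]bis(oxy)}bis(benzene-1,2,3-triyl) hexaacetate | CC(=O)Oc1cc(OC(C)=O)c(Oc2cc(OC(C)=O)c(Oc3cc(OC(C)=O)c(OC(C)=O)c(OC(C)=O)c3)c(OC(C)=O)c2Oc2cc(OC(C)=O)c(OC(C)=O)c(OC(C)=O)c2)c(OC(C)=O)c1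
A1 | alternative 1 | 3-methoxy-4-(triethylsilyloxy)-2-(3,4,5-trimethoxyphenoxy)-4-[1-(2,4,6-trimethoxyphenoxy)ethenyl]cyclobut-2-en-1-one (racemic) | COC1=C(Oc2cc(OC)c(OC)c(OC)c2)C(=O)C1(O[Si](CC)(CC)CC)C(=C)Oc1c(OC)cc(OC)cc1OC
A2 | alternative 1 | 3-methoxy-4-(triethylsilyloxy)-2-(3,4,5-trimethoxyphenoxy)-5-(2,4,6-trimethoxyphenoxy)phenol | Oc1cc(Oc2c(OC)cc(OC)cc2OC)c(O[Si](CC)(CC)CC)c(OC)c1Oc1cc(OC)c(OC)c(OC)c1
A3 | alternative 2 | 5-(benzyloxy)-2,4-bis(3,4,5-trimethoxyphenoxy)benzene-1,3-dicarbaldehyde | O=Cc1cc(OCc2ccccc2)c(Oc2cc(OC)c(OC)c(OC)c2)c(C=O)c1Oc1cc(OC)c(OC)c(OC)c1
A4 | alternative 2 | 5-(benzyloxy)-2,4-bis(3,4,5-trimethoxyphenoxy)benzene-1,3-diol | Oc1cc(OCc2ccccc2)c(Oc2cc(OC)c(OC)c(OC)c2)c(O)c1Oc1cc(OC)c(OC)c(OC)c1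
A5 | alternative 3 | methyl (E)-6-[3,5-dimethoxy-2,4-bis(3,4,5-trimethoxyphenoxy)phenoxy]-3-methoxy-5-oxohex-2-enoate | COC(=O)/C=C(OC)\CC(=O)COc1cc(OC)c(Oc2cc(OC)c(OC)c(OC)c2)c(OC)c1Oc1cc(OC)c(OC)c(OC)c1
A6 | alternative 3 | 2-[3,5-dimethoxy-2,4-bis(3,4,5-trimethoxyphenoxy)phenoxy]-5-methoxybenzene-1,3-diol | Oc1cc(OC)cc(O)c1Oc1cc(OC)c(Oc2cc(OC)c(OC)c(OC)c2)c(OC)c1Oc1cc(OC)c(OC)c(OC)c1
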